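**Retrosynthetic overview**

1. Target 14 ⇐ 12 by O-methylation of the ring A hydroxyl and removal of the ring B pivalate. Ring A is the ring with OCH3 (C1 OCH3, C2 Br, C4 Br, C6 O–ring B); ring B is the tribrominated ring with the free OH.
2. Key disconnection: ring A of 12 ⇐ the cyclohexanone ring of the alpha-aryloxy ketone 9. The strategy rests on the fact that both ring A bromines (C2, C4) are ortho and para to the C1 oxygen while the aryloxy group sits on the other ortho carbon C6, which is the pattern a 2-aryloxycyclohexanone gives on brominative aromatisation. The C2–Br and C4–Br bonds are made in that same operation.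
3. 9 ⇐ trans-2-aryloxycyclohexanol 8 (oxidation) ⇐ phenol 6 (pivaloylation) ⇐ 5 (ortho-bromination) ⇐ aldehyde 3 (Baeyer–Villiger/Dakin) ⇐ 3,5-dibromosalicylaldehyde 1 + cyclohexene oxide 2 (alkyl aryl ether by epoxide opening).
4. Ring order: ring B is bought aromatic and finished first (steps 1–4). Ring A is carried as the saturated carbocycle of 2 and becomes aromatic only in step 6. No ring is closed anywhere in the route.

Key step: step 6

Remark on the chemistry: compounds 3–9 are racemic (one enantiomer is drawn in each SMILES). The stereocentres are removed in steps 5 and 6 and the target is achiral, so no absolute control is needed.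

**Route**

Step 1
Reactants: 1 3,5-dibromosalicylaldehyde; 2 cyclohexene oxide
Product: 3 3,5-dibromo-2-{[(1RS,2RS)-2-hydroxycyclohexyl]oxy}benzaldehyde (trans, racemic)
Conditions: 2 (3 equiv), Cs2CO3 (0.3 equiv), DMF, 100 °C
Reagents that add atoms: none
Why: Base-catalysed SN2 ring opening of the meso epoxide by the phenoxide of 1; backside attack sets the trans relationship of OAr and OH (racemic), the aldehyde is inert to carbonate, and the alkoxide formed is reprotonated by the acidic phenol so the base turns over.

Step 2
Reactants: 3 3,5-dibromo-2-{[(1RS,2RS)-2-hydroxycyclohexyl]oxy}benzaldehyde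
Product: 5 3,5-dibromo-2-{[(1RS,2RS)-2-hydroxycyclohexyl]oxy}phenol, via aryl formate 4 (not isolated)
Conditions: mCPBA (1.5 equiv), CH2Cl2, 0 °C to rt; aq. NaHCO3/Na2S2O3 wash; then K2CO3 (cat.), MeOH, rt
Reagents that add atoms: mCPBA, OOC(=O)c1cccc(Cl)c1
Why: Baeyer–Villiger (Dakin-type) oxidation in which the ortho alkoxy group favours aryl over hydride migration in the Criegee intermediate, giving formate 4, which is cleaved by mild methanolysis; the secondary alcohol and the aryl bromides are inert to the peracid.

Step 3
Reactants: 5 3,5-dibromo-2-{[(1RS,2RS)-2-hydroxycyclohexyl]oxy}phenol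
Product: 6 2,3,5-tribromo-6-{[(1RS,2RS)-2-hydroxycyclohexyl]oxy}phenol
Conditions: NBS (1.0 equiv), i-Pr2NH (10 mol %), CH2Cl2, 0 °C
Reagents that add atoms: N-bromosuccinimide, O=C1CCC(=O)N1Br
Why: Amine-mediated ortho-selective electrophilic bromination of a phenol, in which the N-bromoamine formed in situ is hydrogen-bonded to the hydroxyl and delivers bromine to its only free ortho carbon, while the para carbon is shielded by two flanking bromines and one equivalent at low temperature limits a second bromination.

Step 4
Reactants: 6 2,3,5-tribromo-6-{[(1RS,2RS)-2-hydroxycyclohexyl]oxy}phenol; 7 pivaloyl chloride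
Product: 8 2,3,5-tribromo-6-{[(1RS,2RS)-2-hydroxycyclohexyl]oxy}phenyl pivalate
Conditions: 7 (1.1 equiv), Et3N (1.5 equiv), CH2Cl2, 0 °C
Reagents that add atoms: pivaloyl chloride (compound 7), CC(C)(C)C(Cl)=O
Why: Chemoselective O-acylation, since Et3N ionises only the acidic tribromophenol and its phenoxide is acylated at 0 °C without an acyl-transfer catalyst while the hindered secondary alcohol stays free; the ester later prevents hemiketal formation with the ketone and deactivates ring B.

Step 5
Reactants: 8 2,3,5-tribromo-6-{[(1RS,2RS)-2-hydroxycyclohexyl]oxy}phenyl pivalate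
Product: 9 racemic 2,3,5-tribromo-6-[(2-oxocyclohexyl)oxy]phenyl pivalate
Conditions: Dess–Martin periodinane (1.3 equiv), CH2Cl2, rt
Reagents that add atoms: none
Why: Dess–Martin oxidation of a secondary alcohol to the ketone under neutral conditions that leave the aryl pivalate, the aryl bromides and the alpha-aryloxy carbon untouched; the carbinol stereocentre disappears and the remaining alpha-carbon is racemic.

Step 6
Reactants: 9 racemic 2,3,5-tribromo-6-[(2-oxocyclohexyl)oxy]phenyl pivalate
Product: 12 2,3,5-tribromo-6-(3,5-dibromo-2-hydroxyphenoxy)phenyl pivalate, via 2-aryloxycyclohexenone 10 (not isolated), via 2-aryloxyphenol 11 (not isolated)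
Conditions: Br2 (4.5 equiv), HBr (cat.), glacial AcOH, 20 °C then 70 °C
Reagents that add atoms: bromine, BrBr
Why: Acid-catalysed enolisation of 9, alpha-bromination and loss of HBr should give the 2-aryloxycyclohex-2-enone 10; a second bromination/dehydrobromination at the alpha' (or gamma) carbon gives a cyclohexadienone that tautomerises to the 2-aryloxyphenol 11, whose free hydroxyl then directs two electrophilic aromatic brominations to its open ortho and para carbons (C2 and C4 of ring A). The closest known reaction type is the aromatisation of cyclohexanones and cyclohexenones to ortho/para-brominated phenols with Br2 or CuBr2 by alpha-bromination and dehydrobromination. No ring is closed and no stereocentre is created: the carbocycle that came from cyclohexene oxide only changes its oxidation level, and the racemic alpha-carbon of 9 becomes sp2. The step needs regioselective placement of the two ring A bromines, which is secured because the hydroxyl is a much stronger donor than the twisted, electron-poor aryloxy oxygen and because the two remaining ring A carbons are meta to the hydroxyl, so bromination stops there. It also needs an untouched ring B, which is secured by its acylated oxygen, its three bromines and the fact that its only C–H lies between two bromines. Glacial acetic acid keeps water away from the alpha-bromo-alpha-aryloxy ketone so that elimination should win over hydrolytic loss of the aryloxy group, and the pivalate is expected to tolerate HBr in AcOH at this temperature.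

Step 7
Reactants: 12 2,3,5-tribromo-6-(3,5-dibromo-2-hydroxyphenoxy)phenyl pivalate
Product: 13 2,3,5-tribromo-6-(3,5-dibromo-2-methoxyphenoxy)phenyl pivalate
Conditions: MeI (5 equiv), K2CO3 (1.5 equiv), DMF, 0 °C to rt
Reagents that add atoms: iodomethane, CI
Why: Williamson O-methylation of the ring A phenoxide, which reacts with the small electrophile MeI despite its two ortho substituents; the excess of MeI at low temperature should let the alkylation outrun any base-induced transfer of the bulky pivaloyl group to the ring A oxygen, which would need an eight-membered transition state.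

Step 8
Reactants: 13 2,3,5-tribromo-6-(3,5-dibromo-2-methoxyphenoxy)phenyl pivalate
Product: 14 2,3,5-tribromo-6-(3,5-dibromo-2-methoxyphenoxy)phenol (target)
Conditions: NaOMe (1.5 equiv), MeOH, rt; then 1 M HCl
Reagents that add atoms: none
Why: Base-mediated transesterification (methanolysis) of an aryl ester whose tribromophenoxide is a good leaving group; the aryl methyl ether, the diaryl ether and the aryl bromides are inert to methoxide at room temperature, and acidification gives the free ring B phenol.

**Compound list**

1 | 3,5-dibromosalicylaldehyde (3,5-dibromo-2-hydroxybenzaldehyde) | O=Cc1cc(Br)cc(Br)c1O | starting material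
2 | cyclohexene oxide (cis-7-oxabicyclo[4.1.0]heptane, meso) | C1CC[C@@H]2O[C@@H]2C1 | starting material
3 | 3,5-dibromo-2-{[(1RS,2RS)-2-hydroxycyclohexyl]oxy}benzaldehyde (trans, racemic) | O[C@@H]1CCCC[C@H]1Oc1c(Br)cc(Br)cc1C=O | intermediate
4 | 3,5-dibromo-2-{[(1RS,2RS)-2-hydroxycyclohexyl]oxy}phenyl formate (trans, racemic) | O[C@@H]1CCCC[C@H]1Oc1c(Br)cc(Br)cc1OC=O | intermediate (not isolated)
5 | 3,5-dibromo-2-{[(1RS,2RS)-2-hydroxycyclohexyl]oxy}phenol (trans, racemic) | O[C@@H]1CCCC[C@H]1Oc1c(Br)cc(Br)cc1O | intermediate
6 | 2,3,5-tribromo-6-{[(1RS,2RS)-2-hydroxycyclohexyl]oxy}phenol (trans, racemic) | O[C@@H]1CCCC[C@H]1Oc1c(Br)cc(Br)c(Br)c1O | intermediate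
7 | pivaloyl chloride | CC(C)(C)C(Cl)=O | starting material
8 | 2,3,5-tribromo-6-{[(1RS,2RS)-2-hydroxycyclohexyl]oxy}phenyl pivalate (trans, racemic) | O[C@@H]1CCCC[C@H]1Oc1c(Br)cc(Br)c(Br)c1OC(=O)C(C)(C)C | intermediate
9 | 2,3,5-tribromo-6-[(2-oxocyclohexyl)oxy]phenyl pivalate (racemic; R enantiomer drawn) | O=C1CCCC[C@H]1Oc1c(Br)cc(Br)c(Br)c1OC(=O)C(C)(C)C | intermediate
10 | 2,3,5-tribromo-6-[(6-oxocyclohex-1-en-1-yl)oxy]phenyl pivalate | O=C1CCCC=C1Oc1c(Br)cc(Br)c(Br)c1OC(=O)C(C)(C)C | intermediate (not isolated)
11 | 2,3,5-tribromo-6-(2-hydroxyphenoxy)phenyl pivalate | Oc1ccccc1Oc1c(Br)cc(Br)c(Br)c1OC(=O)C(C)(C)C | intermediate (not isolated)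
12 | 2,3,5-tribromo-6-(3,5-dibromo-2-hydroxyphenoxy)phenyl pivalate | Oc1c(Br)cc(Br)cc1Oc1c(Br)cc(Br)c(Br)c1OC(=O)C(C)(C)C | intermediate
13 | 2,3,5-tribromo-6-(3,5-dibromo-2-methoxyphenoxy)phenyl pivalate | COc1c(Br)cc(Br)cc1Oc1c(Br)cc(Br)c(Br)c1OC(=O)C(C)(C)C | intermediate
14 | 2,3,5-tribromo-6-(3,5-dibromo-2-methoxyphenoxy)phenol | COc1c(Br)cc(Br)cc1Oc1c(Br)cc(Br)c(Br)c1O | target

**Step count and risks**

Total step count: 8. Longest linear sequence: 8 steps (from 1).

Steps most likely to fail:

1. Step 6. The cascade may stall at the alpha-bromo ketone or bromo-enone stage, bromine may add across the enone double bond and end up on a ring A carbon meta to the hydroxyl, or the alpha-bromo-alpha-aryloxy ketone may lose its aryloxy group by acid solvolysis. The fallback separates dehydrogenation from bromination. It sets out from ketone 9: an iodine-catalysed dehydrogenation with DMSO as terminal oxidant (I2 20 mol %, DMSO, 100 °C, a known way from cyclohexanones to phenols) should give 2,3,5-tribromo-6-(2-hydroxyphenoxy)phenyl pivalate 11, which is now isolated. Phenol 11 is then brominated with Br2 (2.1 equiv) in AcOH at room temperature, the hydroxyl directing to its ortho and para carbons, and the route is rejoined at 12.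

2. Step 3. Attack at the para carbon between the two bromines may compete with attack at the ortho carbon, or a second bromination may follow, giving isomeric or over-brominated phenols that are hard to separate. The fallback introduces the third bromine before the aldehyde is converted, where the substitution pattern fixes its position. Purchased 2-bromo-6-hydroxybenzaldehyde F1 is dibrominated ortho and para to its hydroxyl (Br2 2.1 equiv, AcOH, rt) to give 2,3,5-tribromo-6-hydroxybenzaldehyde F2. F2 opens cyclohexene oxide 2 under the conditions of step 1 to give 2,3,5-tribromo-6-{[(1RS,2RS)-2-hydroxycyclohexyl]oxy}benzaldehyde F3. Baeyer–Villiger oxidation with mCPBA then gives 2,3,5-tribromo-6-{[(1RS,2RS)-2-hydroxycyclohexyl]oxy}phenyl formate F4, and methanolysis (K2CO3 cat., MeOH) delivers 6. This fallback sets out from 2 and comes back at 6; its Baeyer–Villiger step runs on a more electron-poor ring and may need longer reaction times.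

3. Step 1. Opening of the secondary epoxide may be sluggish because the phenoxide is hindered (CHO and Br in its two ortho positions) and weakly nucleophilic, and prolonged heating may lead to epoxide oligomerisation or degradation of the aldehyde. The fallback reverses the polarity of the ether formation. It sets out from cyclohexene oxide 2, which is hydrolysed (dilute H2SO4, H2O/THF) to racemic trans-cyclohexane-1,2-diol F5. The monosodium alkoxide of F5 (NaH 1 equiv, F5 in excess, THF/DMF, 0 °C) then displaces fluoride from purchased 3,5-dibromo-2-fluorobenzaldehyde F6 by nucleophilic aromatic substitution, which the ortho formyl group activates, and the route is rejoined at 3.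

**Further compounds**

F0 | step 6 | none | none
F1 | step 3 | 2-bromo-6-hydroxybenzaldehyde | O=Cc1c(O)cccc1Br
F2 | step 3 | 2,3,5-tribromo-6-hydroxybenzaldehyde | O=Cc1c(O)c(Br)cc(Br)c1Br
F3 | step 3 | 2,3,5-tribromo-6-{[(1RS,2RS)-2-hydroxycyclohexyl]oxy}benzaldehyde | O[C@@H]1CCCC[C@H]1Oc1c(Br)cc(Br)c(Br)c1C=O
F4 | step 3 | 2,3,5-tribromo-6-{[(1RS,2RS)-2-hydroxycyclohexyl]oxy}phenyl formate | O[C@@H]1CCCC[C@H]1Oc1c(Br)cc(Br)c(Br)c1OC=O
F5 | step 1 | trans-cyclohexane-1,2-diol (racemic) | O[C@@H]1CCCC[C@H]1O
F6 | step 1 | 3,5-dibromo-2-fluorobenzaldehyde | O=Cc1cc(Br)cc(Br)c1F
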